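G was what I counted. In these flasks, G is the part of the fed D that has turned over with Q before the clock stops.

all flasks: D 23 mM (fed, over 1.5 h); E 5.4 mM (held)

|  | Q | remark | time |
|---|---|---|---|
| gamma | 53 mM | run made earlier |  |
| eta | 90 mM | run made earlier |  |
| Tuesday's | 70.0 mM |  | 1.5 h |
| Friday's | 54.0 mM |  | 1.5 h |
| Monday's | 41.0 mM |  | 1.5 h |

- gamma (time / min: D / %, G / %): 8.00: 10, 7; 15.0: 12, 6; 25.0: 18, 9; 50.0: 24, 33; 90.0: 34, 63
- eta (time / min: D / %, G / %): 20.0: 11, 10; 40.0: 14, 31; 50.0: 18, 39; 80.0: 21, 69; 90.0: 21, 76

(scatter of a reading: 2 percentage points)

- at the start none of X is dissolved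
- candidate steps: D + Q <-> J + G; Q + J <-> Z; J + X <-> L; E <-> X
- percentages count the whole charge, also what has not yet gone in

- part of the D that has reacted at the end, Tuesday's
- part of the D that has reacted at the end, Friday's
- part of the D that has reacted at the end, Monday's
- what raising the concentration of Q from its lowest to its highest value here does to the part of the D that has reacted (changes below 5 percentage points count as none) (it falls / it rises / no change)

I ran the gamma flask in slow motion. In the early part, at 25.0 min, the feed had brought in 27.8% of the charge. D plus G read 27.0%, and more of it stood as D than as G. By the middle, at 50.0 min, the feed stood at 55.6% and the sum at 57.0%, and G had passed D. At the end, at 90.0 min, the sum read 97.0% of a full charge, with D still climbing. So D and G followed the feed within the scatter, and I needed to reckon D alone.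

Q stood above the charge of D, but it need not hold still, since the candidate steps also take it up with J. So what follows is a rough count: one rate for D through the whole feed, in proportion to the Q charged, with any loss of Q lumped into it. Let N be the turnovers, the dosing time divided by the mean life of D. In fractions of the charge, with time in dosing times:

rate of change of D left = 1 − N × D left

D left at the end = (1 − exp(−N)) / N

Turned round, with 1/left put for N inside the exponential:

gamma: D left 34%, N = 2.79, per Q 0.0526 mM⁻¹

eta: D left 21%, N = 4.72, per Q 0.0525 mM⁻¹

The turnovers per mM of Q charged came out alike in both runs, so I carried that number to the new flasks: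

Tuesday's: N = 3.67, reacted 73.5%

Friday's: N = 2.83, reacted 66.8%

Monday's: N = 2.15, reacted 58.9%

The forecast gave 72.5%, 66% and 56% for Tuesday's, Friday's and Monday's and said of the part reacted, as Q goes from lowest to highest, that it rises, reasoning “so rate scales with Q”, and its Monday's figure stood lower than mine.

The flasks gave 72.5%, 64.7% and 55.8%; from the lowest Q to the highest, the part reacted: it rises, by 17 percentage points.

    D + Q ⇌ J + G (K = 0.320, k = 0.0140 M⁻¹ s⁻¹)
    Q + J ⇌ Z, settled at all times (K = 23000 M⁻¹)
    J + X ⇌ L, settled at all times (K = 35000 M⁻¹)
    E ⇌ X, rate k4*(csat - [X]) (kL = 0.0200 s⁻¹)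

My count ran 3.1 points high on Monday's flask. There the forward half-life of D, 0.34 h with the other concentrations as charged, was 0.47 h at 0.873 h, and 46.7% of the charged Q stood free at the end; that middle value, shorter than the dosing time of 1.5 h, makes 2.21 turnovers against my 2.15. The neighbour of Monday's flask with 92 mM of D, at 0.446 equiv of Q, counts the same 2.15 and so 58.9% reacted, but it gave 30.6%, with 9.19% of its Q free.

(The data come from a simulation for an exercise.)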